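**Plan**
- Retrosynthesis: the five benzyl ethers are removed last. Both pyranone rings are opened at O1–C2 and O1''–C2'' to a bis(2-hydroxyaryl 1,3-diketone). C2–C3 and C2''–C3'' are then cut together, each giving an aryl ester next to an acetyl group. The two ester C–O bonds and the C3'–C8'' biaryl bond are cut last.
- Enabling feature: take ring C of unit 1 (O1, C2, C3, C4, C4a, C8a; carries ring B) and ring C of unit 2 (double-primed atoms; carries the 4-methoxyphenyl ring, joined through C8'' to C3'). In each, C3 is a former acetyl methyl carbon, C2 a former aroyl carbonyl carbon, and the C4 ketone sits ortho to the phenolic oxygen (O1 on C8a, O1'' on C8a''). The molecule therefore holds two 2-acyloxyacetophenone patterns.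
- Forward: Suzuki coupling forms C3'–C8'' first. The hindered phenol beside it is anisoylated, the formyl group is oxidised, and the acid is esterified with a second acetophenone. One base treatment moves both acyl groups from O to C, acid then closes both pyranone rings, and hydrogenolysis frees the five phenols.
- Stereochemistry: the target has no stereocentre and nothing is set.

Key step: step 9

Remark: the 3',8'' biaryl axis has no assigned configuration in the target and is made without atroposelection. The 1,3-diketones are drawn as diketo forms although they should exist largely as chelated enols.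

**Step 1**
Reactants: 1 2',4',6'-trihydroxyacetophenone
Product: 2 1-[2,4-bis(benzyloxy)-6-hydroxyphenyl]ethan-1-one
Conditions: BnBr (2.1 equiv), K2CO3 (2.2 equiv), DMF, rt
Reagents that add atoms: benzyl bromide, BrCc1ccccc1
Why: Williamson etherification; the 4-OH and one of the two equivalent ortho OH groups are alkylated, and the remaining phenol is held in a hydrogen bond to the acetyl carbonyl and should resist a third benzylation.

**Step 2**
Reactants: 2 1-[2,4-bis(benzyloxy)-6-hydroxyphenyl]ethan-1-one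
Product: 3 1-[4,6-bis(benzyloxy)-2-hydroxy-3-iodophenyl]ethan-1-one
Conditions: BnMe3N·ICl2 (1.05 equiv), CaCO3, CH2Cl2–MeOH, rt
Reagents that add atoms: benzyltrimethylammonium dichloroiodate, C[N+](C)(C)Cc1ccccc1.Cl[I-]Cl
Why: Electrophilic aromatic iodination; under carbonate buffering the chelated free phenol should direct iodine to C3, ortho to the hydroxyl, as is usual for 2-hydroxy-4,6-dialkoxyacetophenones, and one equivalent limits diiodination.

**Step 3**
Reactants: 4 3-bromo-4-hydroxybenzaldehyde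
Product: 5 4-(benzyloxy)-3-bromobenzaldehyde
Conditions: BnBr (1.1 equiv), K2CO3, DMF, rt
Reagents that add atoms: benzyl bromide, BrCc1ccccc1
Why: Williamson etherification of the only phenol; the aldehyde is inert to carbonate and benzyl bromide.

**Step 4**
Reactants: 5 4-(benzyloxy)-3-bromobenzaldehyde
Product: 6 4-(benzyloxy)-3-(4,4,5,5-tetramethyl-1,3,2-dioxaborolan-2-yl)benzaldehyde
Conditions: B2pin2 (1.2 equiv), Pd(dppf)Cl2 (3 mol %), KOAc (3 equiv), 1,4-dioxane, 90 °C
Reagents that add atoms: bis(pinacolato)diboron, CC1(C)OB(B2OC(C)(C)C(C)(C)O2)OC1(C)C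
Why: Miyaura borylation; the bromide adds oxidatively to zerovalent palladium, and the weak acetate base tolerates the aldehyde and prevents the boronate from coupling with unreacted bromide.

**Step 5**
Reactants: 3 1-[4,6-bis(benzyloxy)-2-hydroxy-3-iodophenyl]ethan-1-one; 6 4-(benzyloxy)-3-(4,4,5,5-tetramethyl-1,3,2-dioxaborolan-2-yl)benzaldehyde (1.3 equiv)
Product: 7 3-[3-acetyl-4,6-bis(benzyloxy)-2-hydroxyphenyl]-4-(benzyloxy)benzaldehyde
Conditions: Pd(OAc)2 (5 mol %), SPhos (10 mol %), K2CO3 (3 equiv), 1,4-dioxane–H2O 5:1, 80 °C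
Reagents that add atoms: none
Why: Suzuki–Miyaura coupling; the electron-rich biarylphosphine supports oxidative addition into the iodophenoxide and reductive elimination to the tri-ortho-substituted biaryl, and carbonate is too weak to condense the aldehyde with the phenoxide-deactivated methyl ketone.

**Step 6**
Reactants: 7 3-[3-acetyl-4,6-bis(benzyloxy)-2-hydroxyphenyl]-4-(benzyloxy)benzaldehyde; 8 4-methoxybenzoyl chloride (1.3 equiv)
Product: 9 2-acetyl-3,5-bis(benzyloxy)-6-[2-(benzyloxy)-5-formylphenyl]phenyl 4-methoxybenzoate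
Conditions: Et3N (2 equiv), DMAP (0.2 equiv), CH2Cl2, 0 °C → rt
Reagents that add atoms: none
Why: DMAP-catalysed O-acylation of a phenol; the acylpyridinium ion overcomes the hydrogen bond and the flanking aryl group, and the amine base cannot enolise the ketone, so no premature acyl shift should occur.

**Step 7**
Reactants: 9 2-acetyl-3,5-bis(benzyloxy)-6-[2-(benzyloxy)-5-formylphenyl]phenyl 4-methoxybenzoate
Product: 10 3-[3-acetyl-4,6-bis(benzyloxy)-2-(4-methoxybenzoyloxy)phenyl]-4-(benzyloxy)benzoic acid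
Conditions: NaClO2, NaH2PO4, 2-methyl-2-butene (excess), t-BuOH–THF–H2O, 0 °C → rt
Reagents that add atoms: sodium chlorite, [Na+].[O-]Cl=O
Why: Pinnick oxidation; the buffered, weakly acidic medium leaves the aryl ester, methyl ketone and benzyl ethers alone, and the alkene traps hypochlorous acid before it can chlorinate the alkoxy arenes.

**Step 8**
Reactants: 10 3-[3-acetyl-4,6-bis(benzyloxy)-2-(4-methoxybenzoyloxy)phenyl]-4-(benzyloxy)benzoic acid; 2 1-[2,4-bis(benzyloxy)-6-hydroxyphenyl]ethan-1-one (1.2 equiv)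
Product: 11 2-acetyl-3,5-bis(benzyloxy)phenyl 3-[3-acetyl-4,6-bis(benzyloxy)-2-(4-methoxybenzoyloxy)phenyl]-4-(benzyloxy)benzoate
Conditions: EDC·HCl (1.5 equiv), DMAP (0.3 equiv), CH2Cl2, rt
Reagents that add atoms: none
Why: Steglich esterification; phenol 2 is the only free hydroxyl present and the existing anisoate is untouched in the absence of strong base.

**Step 9**
Reactants: 11 2-acetyl-3,5-bis(benzyloxy)phenyl 3-[3-acetyl-4,6-bis(benzyloxy)-2-(4-methoxybenzoyloxy)phenyl]-4-(benzyloxy)benzoate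
Product: 12 1-[2,4-bis(benzyloxy)-6-hydroxyphenyl]-3-{4-(benzyloxy)-3-[4,6-bis(benzyloxy)-2-hydroxy-3-[3-(4-methoxyphenyl)-3-oxopropanoyl]phenyl]phenyl}propane-1,3-dione
Conditions: LiN(SiMe3)2 (5 equiv), THF, −78 °C → rt; then 1 M HCl
Reagents that add atoms: none
Why: LiN(SiMe3)2 turns both acetyl groups into lithium enolates, each enolate carbon adds to the carbonyl of the aryl ester on its own ortho oxygen through a six-membered cyclic transition state, and collapse of the two tetrahedral adducts expels the phenoxides, moving both aroyl groups from oxygen to carbon and forming C2–C3 and C2''–C3''. This is the Baker–Venkataraman rearrangement of 2-acyloxyacetophenones, run twice in one substrate. No ring is closed, since the six-membered hemiketal alkoxides are transient and reopen, and no stereocentre is formed. The step needs each enolate to take the acyl group on its own ring and the esters to survive until attacked; the first is secured by the six-membered intramolecular path against only macrocyclic crossed paths, the second by a non-nucleophilic amide base in dry THF. At least two equivalents of base per unit turn each product into its phenoxide–diketonate dianion, which makes both transfers irreversible and should drive the more hindered shift of the anisoate flanked by the biaryl bond. Because the liberated hydroxyls are the future O1 and O1'', the pyranone closure that follows can only give the 8-aryl flavone connectivity.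

**Step 10**
Reactants: 12 1-[2,4-bis(benzyloxy)-6-hydroxyphenyl]-3-{4-(benzyloxy)-3-[4,6-bis(benzyloxy)-2-hydroxy-3-[3-(4-methoxyphenyl)-3-oxopropanoyl]phenyl]phenyl}propane-1,3-dione
Product: 13 5,7-bis(benzyloxy)-2-{4-(benzyloxy)-3-[5,7-bis(benzyloxy)-2-(4-methoxyphenyl)-4-oxo-4H-chromen-8-yl]phenyl}-4H-chromen-4-one
Conditions: TsOH·H2O (0.3 equiv), toluene, 90 °C
Reagents that add atoms: none
Why: Acid-catalysed cyclodehydration of 2-hydroxyaryl 1,3-diketones; each phenol adds to the distal carbonyl and water is lost to give both chromen-4-ones, and any partial loss of a benzyl group would be harmless because all are removed next.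

**Step 11**
Reactants: 13 5,7-bis(benzyloxy)-2-{4-(benzyloxy)-3-[5,7-bis(benzyloxy)-2-(4-methoxyphenyl)-4-oxo-4H-chromen-8-yl]phenyl}-4H-chromen-4-one
Product: 14 podocarpusflavone A
Conditions: H2 (1 atm), Pd/C (10 wt %), THF–MeOH, rt
Reagents that add atoms: none
Why: Catalytic hydrogenolysis of aryl benzyl ethers; the aryl methyl ether and the conjugated pyranone double bonds should be inert at ambient pressure and temperature.

**Compound list**
1 | 2',4',6'-trihydroxyacetophenone | CC(=O)c1c(O)cc(O)cc1O | starting material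
2 | 1-[2,4-bis(benzyloxy)-6-hydroxyphenyl]ethan-1-one | CC(=O)c1c(O)cc(OCc2ccccc2)cc1OCc1ccccc1 | intermediate
3 | 1-[4,6-bis(benzyloxy)-2-hydroxy-3-iodophenyl]ethan-1-one | CC(=O)c1c(O)c(I)c(OCc2ccccc2)cc1OCc1ccccc1 | intermediate
4 | 3-bromo-4-hydroxybenzaldehyde | O=Cc1ccc(O)c(Br)c1 | starting material
5 | 4-(benzyloxy)-3-bromobenzaldehyde | O=Cc1ccc(OCc2ccccc2)c(Br)c1 | intermediate
6 | 4-(benzyloxy)-3-(4,4,5,5-tetramethyl-1,3,2-dioxaborolan-2-yl)benzaldehyde | O=Cc1ccc(OCc2ccccc2)c(B2OC(C)(C)C(C)(C)O2)c1 | intermediate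
7 | 3-[3-acetyl-4,6-bis(benzyloxy)-2-hydroxyphenyl]-4-(benzyloxy)benzaldehyde | CC(=O)c1c(O)c(-c2cc(C=O)ccc2OCc2ccccc2)c(OCc2ccccc2)cc1OCc1ccccc1 | intermediate
8 | 4-methoxybenzoyl chloride | COc1ccc(C(=O)Cl)cc1 | starting material
9 | 2-acetyl-3,5-bis(benzyloxy)-6-[2-(benzyloxy)-5-formylphenyl]phenyl 4-methoxybenzoate | CC(=O)c1c(OC(=O)c2ccc(OC)cc2)c(-c2cc(C=O)ccc2OCc2ccccc2)c(OCc2ccccc2)cc1OCc1ccccc1 | intermediate
10 | 3-[3-acetyl-4,6-bis(benzyloxy)-2-(4-methoxybenzoyloxy)phenyl]-4-(benzyloxy)benzoic acid | CC(=O)c1c(OC(=O)c2ccc(OC)cc2)c(-c2cc(C(=O)O)ccc2OCc2ccccc2)c(OCc2ccccc2)cc1OCc1ccccc1 | intermediate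
11 | 2-acetyl-3,5-bis(benzyloxy)phenyl 3-[3-acetyl-4,6-bis(benzyloxy)-2-(4-methoxybenzoyloxy)phenyl]-4-(benzyloxy)benzoate | CC(=O)c1c(OCc2ccccc2)cc(OCc2ccccc2)cc1OC(=O)c1ccc(OCc2ccccc2)c(-c2c(OCc3ccccc3)cc(OCc3ccccc3)c(C(C)=O)c2OC(=O)c2ccc(OC)cc2)c1 | intermediate
12 | 1-[2,4-bis(benzyloxy)-6-hydroxyphenyl]-3-{4-(benzyloxy)-3-[4,6-bis(benzyloxy)-2-hydroxy-3-[3-(4-methoxyphenyl)-3-oxopropanoyl]phenyl]phenyl}propane-1,3-dione | Oc1cc(OCc2ccccc2)cc(OCc2ccccc2)c1C(=O)CC(=O)c1ccc(OCc2ccccc2)c(-c2c(OCc3ccccc3)cc(OCc3ccccc3)c(C(=O)CC(=O)c3ccc(OC)cc3)c2O)c1 | intermediate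
13 | 5,7-bis(benzyloxy)-2-{4-(benzyloxy)-3-[5,7-bis(benzyloxy)-2-(4-methoxyphenyl)-4-oxo-4H-chromen-8-yl]phenyl}-4H-chromen-4-one | COc1ccc(-c2cc(=O)c3c(OCc4ccccc4)cc(OCc4ccccc4)c(-c4cc(-c5cc(=O)c6c(OCc7ccccc7)cc(OCc7ccccc7)cc6o5)ccc4OCc4ccccc4)c3o2)cc1 | intermediate
14 | podocarpusflavone A | COc1ccc(-c2cc(=O)c3c(O)cc(O)c(-c4cc(-c5cc(=O)c6c(O)cc(O)cc6o5)ccc4O)c3o2)cc1 | target

**Step count**
Total steps: 11. Longest linear sequence: 9 steps (steps 1, 2, 5, 6, 7, 8, 9, 10, 11).

**Steps most likely to fail**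

1. Step 9. The second acyl shift, at the anisoate flanked by the biaryl bond, may stall, or acyl groups may be lost or scrambled between the two esters, leaving half-rearranged mixtures. The fallback stages the two shifts one at a time and sets out from acid 10. LiN(SiMe3)2 (4 equiv, THF, −78 °C → rt) should effect a single Baker–Venkataraman shift to 4-(benzyloxy)-3-{4,6-bis(benzyloxy)-2-hydroxy-3-[3-(4-methoxyphenyl)-3-oxopropanoyl]phenyl}benzoic acid F1. TsOH·H2O in toluene should close this to 4-(benzyloxy)-3-[5,7-bis(benzyloxy)-2-(4-methoxyphenyl)-4-oxo-4H-chromen-8-yl]benzoic acid F2. Esterification with 2 (EDC·HCl, DMAP) should give 2-acetyl-3,5-bis(benzyloxy)phenyl 4-(benzyloxy)-3-[5,7-bis(benzyloxy)-2-(4-methoxyphenyl)-4-oxo-4H-chromen-8-yl]benzoate F3. A second single acyl shift with LiN(SiMe3)2 should give 1-[2,4-bis(benzyloxy)-6-hydroxyphenyl]-3-{4-(benzyloxy)-3-[5,7-bis(benzyloxy)-2-(4-methoxyphenyl)-4-oxo-4H-chromen-8-yl]phenyl}propane-1,3-dione F4. Acid cyclodehydration of F4 comes back to the route at 13.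

2. Step 5. Protodeboronation of the ortho-alkoxy boronate may outrun a slow oxidative addition or transmetalation at the hindered, electron-rich iodophenoxide, or the iodide may be reduced. The fallback masks the phenol before coupling and sets out from 3. MOMCl with NaH in DMF should give 1-[4,6-bis(benzyloxy)-3-iodo-2-(methoxymethoxy)phenyl]ethan-1-one F5. Coupling F5 with 6 (Pd(OAc)2, SPhos, K2CO3, dioxane–H2O) should give 3-[3-acetyl-4,6-bis(benzyloxy)-2-(methoxymethoxy)phenyl]-4-(benzyloxy)benzaldehyde F6. Aqueous HCl in THF at 40 °C removes the acetal and returns to the route at 7.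

3. Step 2. Iodination para to the phenol (C5) or twofold iodination may erode regiochemical purity. The fallback iodinates before benzylation, when the two open ring positions are equivalent by symmetry, and sets out from 1. NIS (1.0 equiv, DMF, 0 °C) should give 1-(2,4,6-trihydroxy-3-iodophenyl)ethan-1-one F7. BnBr (2.0 equiv) with K2CO3 in DMF should then alkylate the 4-OH and the ortho OH remote from iodine, leaving the chelated hydroxyl beside iodine free, and so return to the route at 3.

**Further compounds**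
F1 | step 9 | 4-(benzyloxy)-3-{4,6-bis(benzyloxy)-2-hydroxy-3-[3-(4-methoxyphenyl)-3-oxopropanoyl]phenyl}benzoic acid | COc1ccc(C(=O)CC(=O)c2c(O)c(-c3cc(C(=O)O)ccc3OCc3ccccc3)c(OCc3ccccc3)cc2OCc2ccccc2)cc1
F2 | step 9 | 4-(benzyloxy)-3-[5,7-bis(benzyloxy)-2-(4-methoxyphenyl)-4-oxo-4H-chromen-8-yl]benzoic acid | COc1ccc(-c2cc(=O)c3c(OCc4ccccc4)cc(OCc4ccccc4)c(-c4cc(C(=O)O)ccc4OCc4ccccc4)c3o2)cc1
F3 | step 9 | 2-acetyl-3,5-bis(benzyloxy)phenyl 4-(benzyloxy)-3-[5,7-bis(benzyloxy)-2-(4-methoxyphenyl)-4-oxo-4H-chromen-8-yl]benzoate | COc1ccc(-c2cc(=O)c3c(OCc4ccccc4)cc(OCc4ccccc4)c(-c4cc(C(=O)Oc5cc(OCc6ccccc6)cc(OCc6ccccc6)c5C(C)=O)ccc4OCc4ccccc4)c3o2)cc1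
F4 | step 9 | 1-[2,4-bis(benzyloxy)-6-hydroxyphenyl]-3-{4-(benzyloxy)-3-[5,7-bis(benzyloxy)-2-(4-methoxyphenyl)-4-oxo-4H-chromen-8-yl]phenyl}propane-1,3-dione | COc1ccc(-c2cc(=O)c3c(OCc4ccccc4)cc(OCc4ccccc4)c(-c4cc(C(=O)CC(=O)c5c(O)cc(OCc6ccccc6)cc5OCc5ccccc5)ccc4OCc4ccccc4)c3o2)cc1
F5 | step 5 | 1-[4,6-bis(benzyloxy)-3-iodo-2-(methoxymethoxy)phenyl]ethan-1-one | CC(=O)c1c(OCOC)c(I)c(OCc2ccccc2)cc1OCc1ccccc1
F6 | step 5 | 3-[3-acetyl-4,6-bis(benzyloxy)-2-(methoxymethoxy)phenyl]-4-(benzyloxy)benzaldehyde | CC(=O)c1c(OCOC)c(-c2cc(C=O)ccc2OCc2ccccc2)c(OCc2ccccc2)cc1OCc1ccccc1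
F7 | step 2 | 1-(2,4,6-trihydroxy-3-iodophenyl)ethan-1-one | CC(=O)c1c(O)cc(O)c(I)c1O
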